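**Plan**
- Retrosynthesis: the two bonds that join ring C to ring A, C8a–O1 and C4a–C4, are cut in one step. This gives an (S)-β-hydroxy ester that carries ring B and a ring A piece at the quinone oxidation level (a p-quinone monoketal). The hydroxy ester goes back by C=O reduction to a β-keto ester and by a Claisen C–C cut to an aryl methyl ketone.
- Enabling feature: on ring A the oxygens at C5 and C8 are para. Ring A can therefore be a cyclohexa-2,5-dienone with C5 as carbonyl and C8 as dimethyl ketal, in which C8a is the electrophilic β-carbon (takes O1) and C4a the nucleophilic α-carbon (takes C4).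
- Forward order: the ring B side chain is built first, the dienone is made from a phenol, then ring C closes and ring A aromatizes in one flask. This releases the free 5-OH and the 8-OMe without any protecting group.
- Stereochemistry: C2 is set by asymmetric hydrogenation of the β-keto ester ((R)-BINAP, giving the (S)-carbinol) and is carried through unchanged, since its C–O bond is never broken.

Key step: step 4

Remark: the two compounds that form in the flask in the last step are drawn in their neutral keto forms; in the flask they are potassium enolates and mixtures of epimers at the transient ring-fusion carbons.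

**Step 1**
Reactants: 1 2',6'-dimethoxyacetophenone
Product: 2 methyl 3-(2,6-dimethoxyphenyl)-3-oxopropanoate
Conditions: NaH (2.5 equiv), (MeO)2CO (5 equiv), toluene, 90 °C; then AcOH
Reagents that add atoms: dimethyl carbonate, COC(=O)OC
Why: Crossed Claisen condensation of the methyl ketone enolate with a non-enolizable carbonate, pulled to completion by deprotonation of the β-keto ester product.

**Step 2**
Reactants: 2 methyl 3-(2,6-dimethoxyphenyl)-3-oxopropanoate
Product: 3 methyl (3S)-3-(2,6-dimethoxyphenyl)-3-hydroxypropanoate
Conditions: [RuCl(benzene)((R)-BINAP)]Cl (1 mol %), H2 (50 atm), MeOH, 50 °C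
Reagents that add atoms: none
Why: Noyori asymmetric hydrogenation of a β-keto ester through its chelate to the divalent ruthenium hydride; by analogy with benzoylacetate esters the (R)-BINAP catalyst should deliver hydride to the face that gives the (S)-carbinol.

**Step 3**
Reactants: 4 3,4-dimethoxyphenol
Product: 5 3,4,4-trimethoxycyclohexa-2,5-dien-1-one
Conditions: PhI(OAc)2 (1.1 equiv), MeOH, 0 °C
Reagents that add atoms: methanol, CO
Why: Oxidative dearomatization of a 4-methoxyphenol by trivalent iodine; the phenoxonium ion should be trapped by methanol at the methoxy-bearing para carbon to give the p-quinone monoketal.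

**Step 4**
Reactants: 3 methyl (3S)-3-(2,6-dimethoxyphenyl)-3-hydroxypropanoate; 5 3,4,4-trimethoxycyclohexa-2,5-dien-1-one
Product: 8 (2S)-5-hydroxy-7,8,2',6'-tetramethoxyflavanone, via oxa-Michael adduct 6 (not isolated), via bicyclic β-diketone 7 (not isolated)
Conditions: KOtBu (1.1 equiv) added to 3 + 5 (1.3 equiv), THF, −40 → 0 °C; then TFA (3 equiv), 0 °C → rt
Reagents that add atoms: none
Why: Proposed new method: the potassium alkoxide of 3 should add through oxygen to C8a, the unsubstituted β-carbon of the cross-conjugated dienone 5 (oxa-Michael), the enolate 6 so formed should acylate itself at C4a with the tethered methyl ester (Claisen), and the β-diketone 7, held as its potassium enolate, should lose methanol from the C8 ketal on acidification so that ring A aromatizes, C5=O becoming the free 5-OH and C8 keeping one methoxy group. The closest known reaction types are the Michael–Claisen (Hauser–Kraus-type) annulations of p-quinone monoketals with carbon nucleophiles that carry an ester, the base-mediated oxa-Michael addition of alcohols to cyclohexa-2,5-dienones, and the acid-induced loss of methanol from quinone monoketal adducts; their combination with an oxygen nucleophile and an ester in one partner is without direct precedent. The C8a–O1 bond forms intermolecularly and ring C then closes by a 6-(enolexo)-exo-trig attack of C4a on the ester carbonyl, while ring A is not closed but re-aromatized. No new stereocenter survives: C2 comes from 3 with its C–O bond untouched, and the transient centers C4a and C8a vanish on aromatization. The step needs O- rather than C-attack by 3, addition at C8a rather than C7, and retention of the C2 configuration; these should be secured by the hydroxyl being the only site deprotonated by one equivalent of base at low temperature, by C7 being the deactivated β-carbon of a vinylogous ester, and by immediate trapping of the alkoxide (which limits retro-aldol) together with the enolate form of 7, which shields C3–H from the E1cB ring opening that would racemize C2. The sequence should be driven forward by formation of the stabilized diketonate and finally by aromatization.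

**Compound list**
1 | 2',6'-dimethoxyacetophenone | CC(=O)c1c(OC)cccc1OC | starting material
2 | methyl 3-(2,6-dimethoxyphenyl)-3-oxopropanoate | COC(=O)CC(=O)c1c(OC)cccc1OC | intermediate
3 | methyl (3S)-3-(2,6-dimethoxyphenyl)-3-hydroxypropanoate | COC(=O)C[C@H](O)c1c(OC)cccc1OC | intermediate
4 | 3,4-dimethoxyphenol | COc1ccc(O)cc1OC | starting material
5 | 3,4,4-trimethoxycyclohexa-2,5-dien-1-one | COC1=CC(=O)C=CC1(OC)OC | intermediate
6 | methyl (3S)-3-(2,6-dimethoxyphenyl)-3-[(2,2,3-trimethoxy-5-oxocyclohex-3-en-1-yl)oxy]propanoate (epimers at the ring carbon bearing oxygen; potassium enolate in the flask) | COC(=O)C[C@H](OC1CC(=O)C=C(OC)C1(OC)OC)c1c(OC)cccc1OC | intermediate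
7 | (2S)-2-(2,6-dimethoxyphenyl)-7,8,8-trimethoxy-2,3,8,8a-tetrahydro-4H-chromene-4,5(4aH)-dione (epimers at C4a and C8a; potassium enolate in the flask) | COC1=CC(=O)C2C(=O)C[C@@H](c3c(OC)cccc3OC)OC2C1(OC)OC | intermediate
8 | (2S)-5-hydroxy-7,8,2',6'-tetramethoxyflavanone | COc1cc(O)c2c(c1OC)O[C@H](c1c(OC)cccc1OC)CC2=O | target

**Step count**
Total steps: 4. Longest linear sequence: 3 steps (1 → 2 → 3 → 8).

**Steps most likely to fail**

1. Step 4. The alkoxide of 3 may fragment by retro-aldol cleavage or react through carbon, so that the oxa-Michael/Claisen sequence does not start or the enantiomeric purity erodes; the hindered secondary alkoxide may also add too slowly next to the ketal carbon. The fallback uses known chemistry, sets out from 2 and returns at 8.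
 - Hydrogenation of 2 with the enantiomeric catalyst [RuCl(benzene)((S)-BINAP)]Cl should give methyl (3R)-3-(2,6-dimethoxyphenyl)-3-hydroxypropanoate F1.
 - Mitsunobu etherification (PPh3, DIAD, toluene, 0 °C) with commercial 3-hydroxy-4,5-dimethoxybenzaldehyde should proceed with inversion to methyl (3S)-3-(2,6-dimethoxyphenyl)-3-(5-formyl-2,3-dimethoxyphenoxy)propanoate F2.
 - Baeyer–Villiger oxidation (mCPBA, CH2Cl2) should give methyl (3S)-3-(2,6-dimethoxyphenyl)-3-[5-(formyloxy)-2,3-dimethoxyphenoxy]propanoate F3.
 - Mild methanolysis of the formate (Et3N, MeOH, rt) should give methyl (3S)-3-(2,6-dimethoxyphenyl)-3-(5-hydroxy-2,3-dimethoxyphenoxy)propanoate F4.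
 - Saponification (LiOH, THF/H2O, 0 °C) should give (3S)-3-(2,6-dimethoxyphenyl)-3-(5-hydroxy-2,3-dimethoxyphenoxy)propanoic acid F5.
 - Intramolecular Friedel–Crafts acylation (TFAA, CH2Cl2, 0 °C; then MeOH, NaHCO3) should close ring C at C4a, the only free position ortho to O1, and give 8.

2. Step 2. Hydrogenation of the doubly ortho-substituted ketone may be slow and poorly face-selective, and the electron-rich benzylic carbinol may ionize in warm methanol and lose enantiomeric purity. The fallback replaces asymmetric catalysis by resolution, sets out from 2 and returns at 3. Reduction with NaBH4 (MeOH, 0 °C) should give racemic methyl 3-(2,6-dimethoxyphenyl)-3-hydroxypropanoate F6. Preparative chromatography on a chiral stationary phase (amylose tris(3,5-dimethylphenylcarbamate), supercritical CO2/MeOH) should then deliver 3; the other enantiomer is the compound described as F1 under step 4.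

3. Step 3. The dienone may be over-oxidized or hydrolysed to the quinone during oxidation and isolation, and methanol may attack ortho instead of para. The fallback reaches the same ketal electrochemically, sets out from 4 and returns at 5. O-Methylation (MeI, K2CO3, acetone) should give 1,2,4-trimethoxybenzene F7. Anodic oxidation (Pt anode, KOH, MeOH, constant current, 0 °C) should give the quinone bisketal 1,3,3,6,6-pentamethoxycyclohexa-1,4-diene F8. Monohydrolysis with dilute aqueous acetic acid in acetone should occur at the ketal whose oxocarbenium ion is stabilized by the vinylogous methoxy group and give 5.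

**Further compounds**
F1 | step 4 | methyl (3R)-3-(2,6-dimethoxyphenyl)-3-hydroxypropanoate | COC(=O)C[C@@H](O)c1c(OC)cccc1OC
F2 | step 4 | methyl (3S)-3-(2,6-dimethoxyphenyl)-3-(5-formyl-2,3-dimethoxyphenoxy)propanoate | COC(=O)C[C@H](Oc1cc(C=O)cc(OC)c1OC)c1c(OC)cccc1OC
F3 | step 4 | methyl (3S)-3-(2,6-dimethoxyphenyl)-3-[5-(formyloxy)-2,3-dimethoxyphenoxy]propanoate | COC(=O)C[C@H](Oc1cc(OC=O)cc(OC)c1OC)c1c(OC)cccc1OC
F4 | step 4 | methyl (3S)-3-(2,6-dimethoxyphenyl)-3-(5-hydroxy-2,3-dimethoxyphenoxy)propanoate | COC(=O)C[C@H](Oc1cc(O)cc(OC)c1OC)c1c(OC)cccc1OC
F5 | step 4 | (3S)-3-(2,6-dimethoxyphenyl)-3-(5-hydroxy-2,3-dimethoxyphenoxy)propanoic acid | OC(=O)C[C@H](Oc1cc(O)cc(OC)c1OC)c1c(OC)cccc1OC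
F6 | step 2 | racemic methyl 3-(2,6-dimethoxyphenyl)-3-hydroxypropanoate | COC(=O)CC(O)c1c(OC)cccc1OC
F7 | step 3 | 1,2,4-trimethoxybenzene | COc1ccc(OC)c(OC)c1
F8 | step 3 | 1,3,3,6,6-pentamethoxycyclohexa-1,4-diene | COC1=CC(OC)(OC)C=CC1(OC)OC
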